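**Retrosynthetic overview**
- Last bond: the feruloyl ester C–O bond, made by Steglich acylation of a chalcone allylic alcohol with silyl-protected ferulic acid; all phenols are then freed by buffered fluoride.
- Key C–C bond: Cα–Cβ of the enone, made by an intermolecular Claisen–Schmidt aldol condensation of a ring A methyl ketone with protected 4-hydroxybenzaldehyde, before the base-labile ester exists.
- (Z)-side chain: Still–Gennari olefination of an arylacetaldehyde, then hydride reduction; the co-reduced ketone is restored after selective silylation.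
- Aryl–C3 bond: aromatic Claisen rearrangement of 4-O-allyl-2,4-dihydroxyacetophenone, then oxidative cleavage of the allyl group.
- Rings: none is built; all three benzene rings are bought (2,4-dihydroxyacetophenone, 4-hydroxybenzaldehyde, ferulic acid).

Assumption: the target has no stereocentre, so "single isomer" is taken to mean the (2E)-chalcone, (2E)-ferulate and (2Z)-side-chain alkene exactly as drawn.

**Route**

Step 1
Reactants: 1 2,4-dihydroxyacetophenone; 2 allyl bromide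
Product: 3 1-[2-hydroxy-4-(prop-2-en-1-yloxy)phenyl]ethan-1-one
Conditions: K2CO3 (1.5 equiv), acetone, reflux, 8 h
Reagents that add atoms: none
Why: Williamson O-alkylation in which only the free 4-OH reacts, because the 2-OH is locked in a hydrogen bond to the acetyl carbonyl.

Step 2
Reactants: 3 1-[2-hydroxy-4-(prop-2-en-1-yloxy)phenyl]ethan-1-one
Product: 5 1-[2,4-dihydroxy-3-(prop-2-en-1-yl)phenyl]ethan-1-one, via Claisen dienone 4 (not isolated)
Conditions: PhNEt2, 200 °C, Ar, 8 h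
Reagents that add atoms: none
Why: Aromatic Claisen [3,3]-sigmatropic rearrangement, directed to C3 (between the two oxygens) by the bond fixation of the chelated 2-hydroxyacetophenone, followed by tautomerisation to the phenol.

Step 3
Reactants: 5 1-[2,4-dihydroxy-3-(prop-2-en-1-yl)phenyl]ethan-1-one
Product: 6 1-[2,4-bis(methoxymethoxy)-3-(prop-2-en-1-yl)phenyl]ethan-1-one
Conditions: NaH (2.2 equiv), MOMCl (2.5 equiv), DMF, 0 °C → rt
Reagents that add atoms: chloromethyl methyl ether (MOMCl), COCCl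
Why: Double phenoxide O-alkylation (acetal formation); NaH breaks the chelate of the 2-OH, and the MOM ethers withstand every basic, oxidising and reducing step up to the aldol.

Step 4
Reactants: 6 1-[2,4-bis(methoxymethoxy)-3-(prop-2-en-1-yl)phenyl]ethan-1-one
Product: 8 2-[3-acetyl-2,6-bis(methoxymethoxy)phenyl]acetaldehyde, via vicinal diol 7 (not isolated)
Conditions: OsO4 (2 mol %), NaIO4 (4 equiv), 2,6-lutidine (2 equiv), dioxane/H2O 3:1, rt; used crude
Reagents that add atoms: osmium tetroxide, O=[Os](=O)(=O)=O (catalytic oxygen carrier); sodium periodate, [Na+].[O-]I(=O)(=O)=O; water, O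
Why: Lemieux–Johnson oxidation (catalytic dihydroxylation of the only alkene, then periodate glycol cleavage) gives the arylacetaldehyde without ozone attacking the electron-rich ring.

Step 5
Reactants: 8 2-[3-acetyl-2,6-bis(methoxymethoxy)phenyl]acetaldehyde; 9 ethyl 2-[bis(2,2,2-trifluoroethoxy)phosphoryl]propanoate
Product: 10 ethyl (2Z)-4-[3-acetyl-2,6-bis(methoxymethoxy)phenyl]-2-methylbut-2-enoate
Conditions: 9 (1.3 equiv), KN(SiMe3)2 (1.25 equiv), 18-crown-6 (3 equiv), THF, −78 °C; then 8, −78 °C, 2 h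
Reagents that add atoms: none
Why: Still–Gennari variant of the Horner–Wadsworth–Emmons olefination; the trifluoroethyl phosphonate with a crown-ether-separated potassium ion eliminates fast from the kinetic adduct, placing the ester cis to CH2Ar (Z, typically >15:1), and the aldehyde reacts far faster than the aryl ketone.

Step 6
Reactants: 10 ethyl (2Z)-4-[3-acetyl-2,6-bis(methoxymethoxy)phenyl]-2-methylbut-2-enoate
Product: 11 (2Z)-4-[3-(1-hydroxyethyl)-2,6-bis(methoxymethoxy)phenyl]-2-methylbut-2-en-1-ol (racemic at the carbinol carbon)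
Conditions: iBu2AlH (5 equiv), CH2Cl2, −78 → 0 °C; aq. potassium sodium tartrate work-up
Reagents that add atoms: none
Why: Hydride reduction takes the conjugated ester 1,2 to the (Z)-allylic alcohol without touching the alkene geometry; the aryl ketone is unavoidably reduced to a racemic carbinol whose temporary stereocentre is erased in step 8.

Step 7
Reactants: 11 (2Z)-4-[3-(1-hydroxyethyl)-2,6-bis(methoxymethoxy)phenyl]-2-methylbut-2-en-1-ol
Product: 12 1-[3-[(2Z)-4-[tert-butyl(dimethyl)silyl]oxy-3-methylbut-2-en-1-yl]-2,4-bis(methoxymethoxy)phenyl]ethan-1-ol (racemic)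
Conditions: TBSCl (1.05 equiv), imidazole (2 equiv), CH2Cl2, 0 °C
Reagents that add atoms: tert-butyldimethylsilyl chloride (TBSCl), CC(C)(C)[Si](C)(C)Cl
Why: Sterically controlled silylation: the unhindered primary allylic OH reacts much faster than the secondary benzylic OH flanked by an ortho MOM ether.

Step 8
Reactants: 12 1-[3-[(2Z)-4-[tert-butyl(dimethyl)silyl]oxy-3-methylbut-2-en-1-yl]-2,4-bis(methoxymethoxy)phenyl]ethan-1-ol
Product: 13 1-[3-[(2Z)-4-[tert-butyl(dimethyl)silyl]oxy-3-methylbut-2-en-1-yl]-2,4-bis(methoxymethoxy)phenyl]ethan-1-one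
Conditions: Dess–Martin periodinane (1.3 equiv), NaHCO3, CH2Cl2, 0 °C → rt
Reagents that add atoms: none
Why: Dess–Martin oxidation of the secondary benzylic alcohol restores the methyl ketone under buffered neutral conditions that leave the silyl ether, the acetals and the (Z)-alkene untouched.

Step 9
Reactants: 14 4-hydroxybenzaldehyde
Product: 15 4-(methoxymethoxy)benzaldehyde
Conditions: MOMCl (1.3 equiv), iPr2NEt (1.5 equiv), CH2Cl2, 0 °C → rt
Reagents that add atoms: chloromethyl methyl ether (MOMCl), COCCl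
Why: Phenol O-alkylation; masking the phenol prevents formation of the unreactive phenoxide-aldehyde in the aldol step.

Step 10
Reactants: 13 1-[3-[(2Z)-4-[tert-butyl(dimethyl)silyl]oxy-3-methylbut-2-en-1-yl]-2,4-bis(methoxymethoxy)phenyl]ethan-1-one; 15 4-(methoxymethoxy)benzaldehyde
Product: 17 (2E)-1-[3-[(2Z)-4-[tert-butyl(dimethyl)silyl]oxy-3-methylbut-2-en-1-yl]-2,4-bis(methoxymethoxy)phenyl]-3-[4-(methoxymethoxy)phenyl]prop-2-en-1-one, via aldol adduct 16 (not isolated)
Conditions: 15 (1.2 equiv), KOH (50% aq., 10 equiv), EtOH, 0 °C → rt, 24–36 h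
Reagents that add atoms: none
Why: Claisen–Schmidt crossed aldol condensation; the enolate of the methyl ketone adds to the non-enolisable aldehyde and E1cB dehydration gives the thermodynamically favoured (E)-enone, while the MOM and alkyl silyl ethers tolerate ethanolic KOH.

Step 11
Reactants: 17 (2E)-1-[3-[(2Z)-4-[tert-butyl(dimethyl)silyl]oxy-3-methylbut-2-en-1-yl]-2,4-bis(methoxymethoxy)phenyl]-3-[4-(methoxymethoxy)phenyl]prop-2-en-1-one
Product: 18 (2E)-1-[2,4-dihydroxy-3-[(2Z)-4-hydroxy-3-methylbut-2-en-1-yl]phenyl]-3-(4-hydroxyphenyl)prop-2-en-1-one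
Conditions: 3 M aq. HCl/MeOH (1:4), rt → 40 °C, 3–6 h, monitored
Reagents that add atoms: none
Why: Acid-catalysed acetal and silyl ether methanolysis removes all four protecting groups at a stage where no ester is present to transesterify, under conditions commonly used for prenylated chalcones.

Step 12
Reactants: 18 (2E)-1-[2,4-dihydroxy-3-[(2Z)-4-hydroxy-3-methylbut-2-en-1-yl]phenyl]-3-(4-hydroxyphenyl)prop-2-en-1-one
Product: 19 (2E)-1-[4-[tert-butyl(dimethyl)silyl]oxy-3-[(2Z)-4-[tert-butyl(dimethyl)silyl]oxy-3-methylbut-2-en-1-yl]-2-hydroxyphenyl]-3-[4-[tert-butyl(dimethyl)silyl]oxyphenyl]prop-2-en-1-one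
Conditions: TBSCl (3.5 equiv), imidazole (7 equiv), DMF, 0 °C → rt
Reagents that add atoms: tert-butyldimethylsilyl chloride (TBSCl), CC(C)(C)[Si](C)(C)Cl
Why: Silylation of the primary alcohol and the two free phenols; the 2'-OH, hydrogen-bonded to the carbonyl and flanked by the side chain, stays free as is usual for chelated flavonoid hydroxyls.

Step 13
Reactants: 19 (2E)-1-[4-[tert-butyl(dimethyl)silyl]oxy-3-[(2Z)-4-[tert-butyl(dimethyl)silyl]oxy-3-methylbut-2-en-1-yl]-2-hydroxyphenyl]-3-[4-[tert-butyl(dimethyl)silyl]oxyphenyl]prop-2-en-1-one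
Product: 20 (2E)-1-[4-[tert-butyl(dimethyl)silyl]oxy-2-hydroxy-3-[(2Z)-4-hydroxy-3-methylbut-2-en-1-yl]phenyl]-3-[4-[tert-butyl(dimethyl)silyl]oxyphenyl]prop-2-en-1-one
Conditions: camphorsulfonic acid (10 mol %), MeOH/CH2Cl2 1:1, 0 °C, 1–2 h
Reagents that add atoms: none
Why: Acid-catalysed methanolysis is selective for the primary alkyl silyl ether, because aryl silyl ethers are much more stable to acid (they fall to base or fluoride instead).

Step 14
Reactants: 21 (E)-ferulic acid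
Product: 23 (2E)-3-[4-[tert-butyl(dimethyl)silyl]oxy-3-methoxyphenyl]prop-2-enoic acid, via silyl ester 22 (not isolated)
Conditions: TBSCl (2.5 equiv), imidazole (5 equiv), DMF, rt; then AcOH/THF/H2O 3:1:1, rt
Reagents that add atoms: tert-butyldimethylsilyl chloride (TBSCl), CC(C)(C)[Si](C)(C)Cl
Why: Silylation of phenol and acid followed by selective hydrolysis of the far more labile silyl ester leaves the aryl silyl ether and the (E)-alkene intact.

Step 15
Reactants: 20 (2E)-1-[4-[tert-butyl(dimethyl)silyl]oxy-2-hydroxy-3-[(2Z)-4-hydroxy-3-methylbut-2-en-1-yl]phenyl]-3-[4-[tert-butyl(dimethyl)silyl]oxyphenyl]prop-2-en-1-one; 23 (2E)-3-[4-[tert-butyl(dimethyl)silyl]oxy-3-methoxyphenyl]prop-2-enoic acid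
Product: 24 (2Z)-4-[6-[tert-butyl(dimethyl)silyl]oxy-3-[(2E)-3-[4-[tert-butyl(dimethyl)silyl]oxyphenyl]prop-2-enoyl]-2-hydroxyphenyl]-2-methylbut-2-en-1-yl (2E)-3-[4-[tert-butyl(dimethyl)silyl]oxy-3-methoxyphenyl]prop-2-enoate
Conditions: 23 (1.2 equiv), DCC (1.3 equiv), DMAP (0.1 equiv), CH2Cl2, 0 °C → rt
Reagents that add atoms: none
Why: Steglich esterification acylates the unhindered primary allylic alcohol at oxygen (so no allylic transposition or geometry change), while the chelated, hindered 2'-OH is inert.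

Step 16
Reactants: 24 (2Z)-4-[6-[tert-butyl(dimethyl)silyl]oxy-3-[(2E)-3-[4-[tert-butyl(dimethyl)silyl]oxyphenyl]prop-2-enoyl]-2-hydroxyphenyl]-2-methylbut-2-en-1-yl (2E)-3-[4-[tert-butyl(dimethyl)silyl]oxy-3-methoxyphenyl]prop-2-enoate
Product: 25 gemichalcone A, (2Z)-4-[2,6-dihydroxy-3-[(2E)-3-(4-hydroxyphenyl)prop-2-enoyl]phenyl]-2-methylbut-2-en-1-yl (2E)-3-(4-hydroxy-3-methoxyphenyl)prop-2-enoate
Conditions: Bu4NF (3.3 equiv), AcOH (3.5 equiv), THF, 0 °C
Reagents that add atoms: none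
Why: Fluoride-mediated desilylation of the three aryl silyl ethers, buffered with acetic acid so each phenoxide is protonated as it forms and the allylic ester, the enone and all three alkene geometries survive.

**Compound list**
1 | 2,4-dihydroxyacetophenone, 1-(2,4-dihydroxyphenyl)ethan-1-one | CC(=O)c1ccc(O)cc1O | starting material
2 | allyl bromide, 3-bromoprop-1-ene | C=CCBr | starting material
3 | 1-[2-hydroxy-4-(prop-2-en-1-yloxy)phenyl]ethan-1-one | CC(=O)c1ccc(OCC=C)cc1O | intermediate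
4 | 4-acetyl-3-hydroxy-2-(prop-2-en-1-yl)cyclohexa-3,5-dien-1-one (racemic Claisen dienone) | CC(=O)C1=C(O)C(CC=C)C(=O)C=C1 | intermediate
5 | 1-[2,4-dihydroxy-3-(prop-2-en-1-yl)phenyl]ethan-1-one | CC(=O)c1ccc(O)c(CC=C)c1O | intermediate
6 | 1-[2,4-bis(methoxymethoxy)-3-(prop-2-en-1-yl)phenyl]ethan-1-one | CC(=O)c1ccc(OCOC)c(CC=C)c1OCOC | intermediate
7 | 1-[3-(2,3-dihydroxypropyl)-2,4-bis(methoxymethoxy)phenyl]ethan-1-one (racemic) | CC(=O)c1ccc(OCOC)c(CC(O)CO)c1OCOC | intermediate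
8 | 2-[3-acetyl-2,6-bis(methoxymethoxy)phenyl]acetaldehyde | CC(=O)c1ccc(OCOC)c(CC=O)c1OCOC | intermediate
9 | ethyl 2-[bis(2,2,2-trifluoroethoxy)phosphoryl]propanoate (racemic) | CCOC(=O)C(C)P(=O)(OCC(F)(F)F)OCC(F)(F)F | starting material
10 | ethyl (2Z)-4-[3-acetyl-2,6-bis(methoxymethoxy)phenyl]-2-methylbut-2-enoate | CCOC(=O)/C(C)=C\Cc1c(OCOC)ccc(C(C)=O)c1OCOC | intermediate
11 | (2Z)-4-[3-(1-hydroxyethyl)-2,6-bis(methoxymethoxy)phenyl]-2-methylbut-2-en-1-ol (racemic carbinol) | CC(O)c1ccc(OCOC)c(C/C=C(/C)CO)c1OCOC | intermediate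
12 | 1-[3-[(2Z)-4-[tert-butyl(dimethyl)silyl]oxy-3-methylbut-2-en-1-yl]-2,4-bis(methoxymethoxy)phenyl]ethan-1-ol (racemic) | CC(O)c1ccc(OCOC)c(C/C=C(/C)CO[Si](C)(C)C(C)(C)C)c1OCOC | intermediate
13 | 1-[3-[(2Z)-4-[tert-butyl(dimethyl)silyl]oxy-3-methylbut-2-en-1-yl]-2,4-bis(methoxymethoxy)phenyl]ethan-1-one | CC(=O)c1ccc(OCOC)c(C/C=C(/C)CO[Si](C)(C)C(C)(C)C)c1OCOC | intermediate
14 | 4-hydroxybenzaldehyde | O=Cc1ccc(O)cc1 | starting material
15 | 4-(methoxymethoxy)benzaldehyde | COCOc1ccc(C=O)cc1 | intermediate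
16 | 1-[3-[(2Z)-4-[tert-butyl(dimethyl)silyl]oxy-3-methylbut-2-en-1-yl]-2,4-bis(methoxymethoxy)phenyl]-3-hydroxy-3-[4-(methoxymethoxy)phenyl]propan-1-one (racemic aldol adduct) | COCOc1ccc(C(O)CC(=O)c2ccc(OCOC)c(C/C=C(/C)CO[Si](C)(C)C(C)(C)C)c2OCOC)cc1 | intermediate
17 | (2E)-1-[3-[(2Z)-4-[tert-butyl(dimethyl)silyl]oxy-3-methylbut-2-en-1-yl]-2,4-bis(methoxymethoxy)phenyl]-3-[4-(methoxymethoxy)phenyl]prop-2-en-1-one | COCOc1ccc(/C=C/C(=O)c2ccc(OCOC)c(C/C=C(/C)CO[Si](C)(C)C(C)(C)C)c2OCOC)cc1 | intermediate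
18 | (2E)-1-[2,4-dihydroxy-3-[(2Z)-4-hydroxy-3-methylbut-2-en-1-yl]phenyl]-3-(4-hydroxyphenyl)prop-2-en-1-one | O=C(/C=C/c1ccc(O)cc1)c1ccc(O)c(C/C=C(/C)CO)c1O | intermediate
19 | (2E)-1-[4-[tert-butyl(dimethyl)silyl]oxy-3-[(2Z)-4-[tert-butyl(dimethyl)silyl]oxy-3-methylbut-2-en-1-yl]-2-hydroxyphenyl]-3-[4-[tert-butyl(dimethyl)silyl]oxyphenyl]prop-2-en-1-one | O=C(/C=C/c1ccc(O[Si](C)(C)C(C)(C)C)cc1)c1ccc(O[Si](C)(C)C(C)(C)C)c(C/C=C(/C)CO[Si](C)(C)C(C)(C)C)c1O | intermediate
20 | (2E)-1-[4-[tert-butyl(dimethyl)silyl]oxy-2-hydroxy-3-[(2Z)-4-hydroxy-3-methylbut-2-en-1-yl]phenyl]-3-[4-[tert-butyl(dimethyl)silyl]oxyphenyl]prop-2-en-1-one | O=C(/C=C/c1ccc(O[Si](C)(C)C(C)(C)C)cc1)c1ccc(O[Si](C)(C)C(C)(C)C)c(C/C=C(/C)CO)c1O | intermediate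
21 | (E)-ferulic acid, (2E)-3-(4-hydroxy-3-methoxyphenyl)prop-2-enoic acid | COc1cc(/C=C/C(=O)O)ccc1O | starting material
22 | tert-butyl(dimethyl)silyl (2E)-3-[4-[tert-butyl(dimethyl)silyl]oxy-3-methoxyphenyl]prop-2-enoate | COc1cc(/C=C/C(=O)O[Si](C)(C)C(C)(C)C)ccc1O[Si](C)(C)C(C)(C)C | intermediate
23 | (2E)-3-[4-[tert-butyl(dimethyl)silyl]oxy-3-methoxyphenyl]prop-2-enoic acid | COc1cc(/C=C/C(=O)O)ccc1O[Si](C)(C)C(C)(C)C | intermediate
24 | (2Z)-4-[6-[tert-butyl(dimethyl)silyl]oxy-3-[(2E)-3-[4-[tert-butyl(dimethyl)silyl]oxyphenyl]prop-2-enoyl]-2-hydroxyphenyl]-2-methylbut-2-en-1-yl (2E)-3-[4-[tert-butyl(dimethyl)silyl]oxy-3-methoxyphenyl]prop-2-enoate | COc1cc(/C=C/C(=O)OC/C(C)=C\Cc2c(O[Si](C)(C)C(C)(C)C)ccc(C(=O)/C=C/c3ccc(O[Si](C)(C)C(C)(C)C)cc3)c2O)ccc1O[Si](C)(C)C(C)(C)C | intermediate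
25 | gemichalcone A, (2Z)-4-[2,6-dihydroxy-3-[(2E)-3-(4-hydroxyphenyl)prop-2-enoyl]phenyl]-2-methylbut-2-en-1-yl (2E)-3-(4-hydroxy-3-methoxyphenyl)prop-2-enoate | COc1cc(/C=C/C(=O)OC/C(C)=C\Cc2c(O)ccc(C(=O)/C=C/c3ccc(O)cc3)c2O)ccc1O | target

**Totals**
Total steps: 16. Longest linear sequence: 14 (steps 1–8, 10–13, 15, 16).

**Three steps most likely to fail, with fallbacks**

Step 2 (thermal Claisen: C3 versus C5 regiochemistry, charring at 200 °C). The fallback sets out from 1 and comes back at 6, making the aryl–allyl bond by cross-coupling instead of a sigmatropic shift. I2/HIO3 in aqueous EtOH iodinates 1 between the two hydroxyls to give 1-(2,4-dihydroxy-3-iodophenyl)ethan-1-one F1 (any 5-iodo isomer is removed by crystallisation). NaH/MOMCl in DMF then gives 1-[3-iodo-2,4-bis(methoxymethoxy)phenyl]ethan-1-one F2. Stille coupling of F2 with CH2=CHCH2SnBu3 (Pd(PPh3)4, DMF, 90 °C) delivers 6, so the halogen fixes the regiochemistry.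

Step 5 (Z-selectivity and base sensitivity of the enolisable arylacetaldehyde). The fallback sets out from 8 and comes back at 13, replacing the phosphonate olefination and ester reduction by a vinyl iodide and cross-coupling sequence, which also makes steps 6–8 unnecessary. Ethyltriphenylphosphonium iodide is deprotonated with n-BuLi in THF to ethylidenetriphenylphosphorane F3, iodinated with I2 at −78 °C to (1-iodoethyl)triphenylphosphonium iodide F4, and deprotonated with NaN(SiMe3)2 to (1-iodoethylidene)triphenylphosphorane F5. Wittig reaction of F5 with 8 at −78 °C gives 1-[3-[(2Z)-3-iodobut-2-en-1-yl]-2,4-bis(methoxymethoxy)phenyl]ethan-1-one F6, with iodine cis to CH2Ar. Stille coupling of F6 with Bu3SnCH2OH (Pd(PPh3)4, toluene, 90 °C) replaces iodine by CH2OH with retention, giving 1-[3-[(2Z)-4-hydroxy-3-methylbut-2-en-1-yl]-2,4-bis(methoxymethoxy)phenyl]ethan-1-one F7, in which the ketone was never reduced. TBSCl/imidazole then gives 13.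

Step 11 (acidic unmasking beside a hydroxylated prenyl-type chain: risk of chroman or dihydrobenzofuran formation and chalcone–flavanone cyclisation). The fallback sets out from 17 and comes back at 19, replacing protic acid solvolysis by Lewis-acid silyl exchange so that the free allylic alcohol never meets acid. Me3SiOSO2CF3 with 2,2'-bipyridyl in MeCN (0 °C → rt) converts the three aryl MOM ethers into the tris(trimethylsilyl) ether (2E)-1-[3-[(2Z)-4-[tert-butyl(dimethyl)silyl]oxy-3-methylbut-2-en-1-yl]-2,4-bis(trimethylsilyloxy)phenyl]-3-[4-(trimethylsilyloxy)phenyl]prop-2-en-1-one F8. Aqueous work-up hydrolyses F8 to (2E)-1-[3-[(2Z)-4-[tert-butyl(dimethyl)silyl]oxy-3-methylbut-2-en-1-yl]-2,4-dihydroxyphenyl]-3-(4-hydroxyphenyl)prop-2-en-1-one F9, with the alkyl silyl ether still in place. TBSCl (2.3 equiv)/imidazole in DMF silylates the two non-chelated phenols of F9 to give 19.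

**Further compounds**
F1 | step 2 | 1-(2,4-dihydroxy-3-iodophenyl)ethan-1-one | CC(=O)c1ccc(O)c(I)c1O
F2 | step 2 | 1-[3-iodo-2,4-bis(methoxymethoxy)phenyl]ethan-1-one | CC(=O)c1ccc(OCOC)c(I)c1OCOC
F3 | step 5 | ethylidenetriphenylphosphorane | CC=P(c1ccccc1)(c1ccccc1)c1ccccc1
F4 | step 5 | (1-iodoethyl)triphenylphosphonium iodide | CC(I)[P+](c1ccccc1)(c1ccccc1)c1ccccc1.[I-]
F5 | step 5 | (1-iodoethylidene)triphenylphosphorane | CC(I)=P(c1ccccc1)(c1ccccc1)c1ccccc1
F6 | step 5 | 1-[3-[(2Z)-3-iodobut-2-en-1-yl]-2,4-bis(methoxymethoxy)phenyl]ethan-1-one | CC(=O)c1ccc(OCOC)c(C/C=C(/C)I)c1OCOC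
F7 | step 5 | 1-[3-[(2Z)-4-hydroxy-3-methylbut-2-en-1-yl]-2,4-bis(methoxymethoxy)phenyl]ethan-1-one | CC(=O)c1ccc(OCOC)c(C/C=C(/C)CO)c1OCOC
F8 | step 11 | (2E)-1-[3-[(2Z)-4-[tert-butyl(dimethyl)silyl]oxy-3-methylbut-2-en-1-yl]-2,4-bis(trimethylsilyloxy)phenyl]-3-[4-(trimethylsilyloxy)phenyl]prop-2-en-1-one | C[Si](C)(C)Oc1ccc(/C=C/C(=O)c2ccc(O[Si](C)(C)C)c(C/C=C(/C)CO[Si](C)(C)C(C)(C)C)c2O[Si](C)(C)C)cc1
F9 | step 11 | (2E)-1-[3-[(2Z)-4-[tert-butyl(dimethyl)silyl]oxy-3-methylbut-2-en-1-yl]-2,4-dihydroxyphenyl]-3-(4-hydroxyphenyl)prop-2-en-1-one | O=C(/C=C/c1ccc(O)cc1)c1ccc(O)c(C/C=C(/C)CO[Si](C)(C)C(C)(C)C)c1O
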